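**Retrosynthetic overview**

1. Berkazaphilone C ⇐ its bis-MOM ether 20; only the two phenols are protected.
2. Ring A is closed last: 6-endo oxa-Michael addition of the C1 hydroxyl onto the enynone obtained by Sonogashira coupling of β-chloroenone 17 with (E)-pent-3-en-1-yne (C4a–C4 and O2–C3).
3. Ring B comes from the key step: Cp2TiCl opens a terminal epoxide to the C8a radical, which closes C8a–C4a 6-endo-dig onto a chloroethynyl ketone (16 → 17), releasing C1–OH and setting C8a.
4. 16 ⇐ chloroethynyllithium + Seebach dioxolanone (C6 acyl donor); C7/C8 ⇐ aldol of the (S)-lactic acid/pivaldehyde dioxolanone enolate with acrolein, the aldolate being trapped by the protected orsellinoyl chloride.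
5. Ring order: orsellinate arene (methyl acetoacetate self-condensation) → carbocyclic ring B → pyran ring A.

Assumption: atom labels C1–C8a and O2 are the isochromene locants of the target, and (E)-pent-3-en-1-yne is bought as the pure E isomer.

**Step 1**
Reactants: 1 methyl acetoacetate (2 equiv)
Product: 2 methyl orsellinate (methyl 2,4-dihydroxy-6-methylbenzoate)
Conditions: NaH, THF, 0 °C; n-BuLi, −78 °C; then reflux; aq HCl
Reagents that add atoms: none
Why: Self-condensation of the acetoacetate dianion (Claisen acylation at C4 by the ester of a second molecule, then intramolecular aldol condensation and aromatisation of the triketo ester) is the known biomimetic route to methyl orsellinate; no stereocentre is formed.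

**Step 2**
Reactants: 2 methyl orsellinate
Product: 3 methyl 2,4-bis(methoxymethoxy)-6-methylbenzoate
Conditions: MOMCl, NaH, DMF, 0 °C to rt
Reagents that add atoms: chloromethyl methyl ether, COCCl
Why: Williamson O-alkylation of both phenoxides, with NaH/DMF chosen because the 2-OH is hydrogen-bonded to the ester.

**Step 3**
Reactants: 3 methyl 2,4-bis(methoxymethoxy)-6-methylbenzoate
Product: 4 2,4-bis(methoxymethoxy)-6-methylbenzoic acid
Conditions: KOH, MeOH/H2O, 80 °C; then aq HCl to pH 4, 0 °C
Reagents that add atoms: potassium hydroxide, [K+].[OH-]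
Why: Saponification of the hindered ester under forcing base, which the base-stable MOM acetals survive, followed by cold, mild acidification.

**Step 4**
Reactants: 5 (S)-lactic acid; 6 pivaldehyde
Product: 7 (2S,5S)-2-tert-butyl-5-methyl-1,3-dioxolan-4-one
Conditions: TsOH·H2O (cat.), H2SO4 (cat.), pentane, reflux (Dean–Stark); crystallise at −78 °C
Reagents that add atoms: none
Why: Acid-catalysed acetalisation with azeotropic water removal (Seebach self-regeneration-of-stereocentres template) leaves the lactic acid centre (5S) untouched and forms the acetal carbon under thermodynamic control as the cis (2S) isomer, purified by cold crystallisation.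

**Step 5**
Reactants: 7 (2S,5S)-2-tert-butyl-5-methyl-1,3-dioxolan-4-one; 8 acrolein; 4 2,4-bis(methoxymethoxy)-6-methylbenzoic acid
Product: 12 (1R)-1-[(2S,4R)-2-tert-butyl-4-methyl-5-oxo-1,3-dioxolan-4-yl]prop-2-en-1-yl 2,4-bis(methoxymethoxy)-6-methylbenzoate, via lithium enolate 9 (not isolated), via lithium aldolate 10 (not isolated), via acid chloride 11 (not isolated)
Conditions: 4, 1-chloro-N,N,2-trimethylprop-1-en-1-amine, CH2Cl2, rt (gives 11); 7, LiN(SiMe3)2, THF, −78 °C; 8, −78 °C; then 11, DMAP (cat.), −78 to −30 °C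
Reagents that add atoms: none
Why: Seebach aldol addition then O-acylation of the aldolate: acrolein adds 1,2 to the planar enolate anti to tert-butyl, regenerating the lactic acid centre as C7 (R), and a Zimmerman–Traxler chair with vinyl equatorial and Me cis to OLi predicts the (R)-carbinol C8 (d.r. of roughly 4:1 expected, minor epimer removed after acylation by the electrophilic aroyl chloride).

**Step 6**
Reactants: 12 (the allylic ester from step 5)
Product: 13 (R)-[(2S,4R)-2-tert-butyl-4-methyl-5-oxo-1,3-dioxolan-4-yl](oxiran-2-yl)methyl 2,4-bis(methoxymethoxy)-6-methylbenzoate (both epimers at the epoxide carbon)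
Conditions: mCPBA, CH2Cl2, 40 °C
Reagents that add atoms: 3-chloroperbenzoic acid, OOC(=O)c1cccc(Cl)c1
Why: Prilezhaev epoxidation of the only alkene; the configuration of the new epoxide carbon (the future C8a) is deliberately uncontrolled because it becomes a planar radical in step 8.

**Step 7**
Reactants: 13 (the epoxide from step 6); 14 (E)-1,2-dichloroethene
Product: 16 (1R,2R)-5-chloro-2-hydroxy-2-methyl-1-(oxiran-2-yl)-3-oxopent-4-yn-1-yl 2,4-bis(methoxymethoxy)-6-methylbenzoate, via chloroethynyllithium 15 (not isolated)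
Conditions: 14, MeLi (2 equiv), Et2O, 0 °C; then 13, THF, −78 °C; AcOH, −78 °C
Reagents that add atoms: none
Why: Acetylide addition to the activated lactone carbonyl of the dioxolanone (chloroethynyllithium by Kende's dehydrochlorination/lithiation of dichloroethene) gives a tetrahedral alkoxide that is stable at −78 °C and collapses on protonation to the ynone, releasing pivaldehyde and the free C7 alcohol with C7 and C8 unchanged, while the hindered benzoate and the epoxide are inert.

**Step 8**
Reactants: 16 (the epoxy chloroynone from step 7)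
Product: 17 (1R,2R,6R)-5-chloro-2-hydroxy-6-(hydroxymethyl)-2-methyl-3-oxocyclohex-4-en-1-yl 2,4-bis(methoxymethoxy)-6-methylbenzoate
Conditions: Cp2TiCl2 (20 mol %), Mn dust, 2,4,6-collidine·HCl, THF, rt, slow addition of 16
Reagents that add atoms: none
Why: Proposed new method: Nugent–RajanBabu/Gansäuer epoxide opening by Cp2TiCl (trivalent titanium) gives the secondary β-titanoxy radical at C8a from both epoxide epimers, and this nucleophilic radical attacks the chlorine-bearing β-carbon C4a of the ynone 6-endo-dig (the mode favoured when the carbonyl lies inside the forming ring, as for 4-oxohex-5-enyl radicals); the in-ring vinyl radical cannot expel Cl and is quenched to the β-chloroenone, and C8a is set trans to the C8 acyloxy group because CH2OTi and OCOAr are both pseudo-equatorial in the half-chair transition state (minor epimer removed by chromatography); the closest known reactions are titanocene-mediated epoxide–alkyne and epoxide–enone radical cyclisations and 6-endo radical closures onto vinyl ketones.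

**Step 9**
Reactants: 17 (the β-chloroenone from step 8); 18 (E)-pent-3-en-1-yne
Product: 20 (7R,8R,8aR)-7-hydroxy-7-methyl-6-oxo-3-[(E)-prop-1-enyl]-6,7,8,8a-tetrahydro-1H-isochromen-8-yl 2,4-bis(methoxymethoxy)-6-methylbenzoate, via enynone 19 (not isolated)
Conditions: PdCl2(PPh3)2 (5 mol %), CuI (10 mol %), Et3N, THF, rt; then DABCO (20 mol %), 40 °C
Reagents that add atoms: none
Why: Sonogashira coupling of the vinylogous acyl chloride gives enynone 19, whose primary alcohol adds to the δ-carbon C3 of the ynenone (amine-mediated 6-endo-dig oxa-Michael, a 1,6-addition) to close ring A without creating a stereocentre, and the weak amine bases avoid E1cB loss of the C8 ester.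

**Step 10**
Reactants: 20 (bis-MOM berkazaphilone C)
Product: 21 berkazaphilone C
Conditions: TFA, CH2Cl2, 0 °C; aq NaHCO3
Reagents that add atoms: none
Why: Acidolysis of the two aryl MOM acetals at low temperature leaves the vinylogous ester, the tertiary α-ketol and the hindered benzoate intact and touches no stereocentre.

**Compound list**

1 | methyl acetoacetate | COC(=O)CC(C)=O | starting material
2 | methyl orsellinate | COC(=O)c1c(C)cc(O)cc1O | intermediate
3 | methyl 2,4-bis(methoxymethoxy)-6-methylbenzoate | COCOc1cc(C)c(C(=O)OC)c(OCOC)c1 | intermediate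
4 | 2,4-bis(methoxymethoxy)-6-methylbenzoic acid | COCOc1cc(C)c(C(=O)O)c(OCOC)c1 | intermediate
5 | (S)-lactic acid | C[C@H](O)C(=O)O | starting material
6 | pivaldehyde | CC(C)(C)C=O | starting material
7 | (2S,5S)-2-tert-butyl-5-methyl-1,3-dioxolan-4-one | C[C@@H]1O[C@H](C(C)(C)C)OC1=O | intermediate
8 | acrolein | C=CC=O | starting material
9 | lithium (2S)-2-tert-butyl-5-methyl-1,3-dioxol-4-olate (enolate of 7) | CC1=C(O[Li])O[C@@H](C(C)(C)C)O1 | intermediate
10 | lithium (1R)-1-[(2S,4R)-2-tert-butyl-4-methyl-5-oxo-1,3-dioxolan-4-yl]prop-2-en-1-olate | C[C@]1([C@H](O[Li])C=C)O[C@H](C(C)(C)C)OC1=O | intermediate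
11 | 2,4-bis(methoxymethoxy)-6-methylbenzoyl chloride | COCOc1cc(C)c(C(Cl)=O)c(OCOC)c1 | intermediate
12 | (1R)-1-[(2S,4R)-2-tert-butyl-4-methyl-5-oxo-1,3-dioxolan-4-yl]prop-2-en-1-yl 2,4-bis(methoxymethoxy)-6-methylbenzoate | C[C@]1([C@H](OC(=O)c2c(C)cc(OCOC)cc2OCOC)C=C)O[C@H](C(C)(C)C)OC1=O | intermediate
13 | (R)-[(2S,4R)-2-tert-butyl-4-methyl-5-oxo-1,3-dioxolan-4-yl](oxiran-2-yl)methyl 2,4-bis(methoxymethoxy)-6-methylbenzoate, epoxide carbon unassigned | C[C@]1([C@H](OC(=O)c2c(C)cc(OCOC)cc2OCOC)C2CO2)O[C@H](C(C)(C)C)OC1=O | intermediate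
14 | (E)-1,2-dichloroethene | Cl/C=C/Cl | starting material
15 | chloroethynyllithium | [Li]C#CCl | intermediate
16 | (1R,2R)-5-chloro-2-hydroxy-2-methyl-1-(oxiran-2-yl)-3-oxopent-4-yn-1-yl 2,4-bis(methoxymethoxy)-6-methylbenzoate | C[C@@](O)([C@H](OC(=O)c1c(C)cc(OCOC)cc1OCOC)C1CO1)C(=O)C#CCl | intermediate
17 | (1R,2R,6R)-5-chloro-2-hydroxy-6-(hydroxymethyl)-2-methyl-3-oxocyclohex-4-en-1-yl 2,4-bis(methoxymethoxy)-6-methylbenzoate | ClC1=CC(=O)[C@](C)(O)[C@H](OC(=O)c2c(C)cc(OCOC)cc2OCOC)[C@H]1CO | intermediate
18 | (E)-pent-3-en-1-yne | C/C=C/C#C | starting material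
19 | (1R,2R,6R)-2-hydroxy-6-(hydroxymethyl)-2-methyl-3-oxo-5-[(E)-pent-3-en-1-ynyl]cyclohex-4-en-1-yl 2,4-bis(methoxymethoxy)-6-methylbenzoate | C/C=C/C#CC1=CC(=O)[C@](C)(O)[C@H](OC(=O)c2c(C)cc(OCOC)cc2OCOC)[C@H]1CO | intermediate
20 | (7R,8R,8aR)-7-hydroxy-7-methyl-6-oxo-3-[(E)-prop-1-enyl]-6,7,8,8a-tetrahydro-1H-isochromen-8-yl 2,4-bis(methoxymethoxy)-6-methylbenzoate | C/C=C/C1=CC2=CC(=O)[C@](C)(O)[C@H](OC(=O)c3c(C)cc(OCOC)cc3OCOC)[C@H]2CO1 | intermediate
21 | berkazaphilone C, (7R,8R,8aR)-7-hydroxy-7-methyl-6-oxo-3-[(E)-prop-1-enyl]-6,7,8,8a-tetrahydro-1H-isochromen-8-yl 2,4-dihydroxy-6-methylbenzoate | C/C=C/C1=CC2=CC(=O)[C@](C)(O)[C@H](OC(=O)c3c(C)cc(O)cc3O)[C@H]2CO1 | target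

**Step count and risks**

Total: 10 steps. Longest linear sequence: 9 steps (steps 1–3, then 5–10); 7 steps from (S)-lactic acid.

The three steps most likely to fail are 8, 5 and 7.

Step 8 is the weakest point. The radical could close 5-exo instead of 6-endo, the chloroalkyne could be reduced, or the organotitanium could β-eliminate. The fallback sets out from 13 and comes back at 20. Lithioacetonitrile (2.2 equiv, THF, −78 °C) opens the dioxolanone to the β-ketonitrile F1. Stoichiometric Cp2TiCl (from Cp2TiCl2 and Zn) then generates the same C8a radical, which adds 6-exo-dig to the nitrile carbon, a known titanocene epoxynitrile cyclisation; acidic hydrolysis of the imine gives the cyclohexane-1,3-dione F2. TsCl/Et3N sulfonylates the vinylogous acid on the less hindered C4a oxygen to give the enol tosylate F3. F3 then undergoes the Sonogashira coupling with 18 and the oxa-Michael closure of step 9 to give 20.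

Step 5 may give poor selectivity at C8, and the hindered lithium aldolate may acylate sluggishly or revert. The fallback sets out from 7 and comes back at 12. Enolate 9 is C-acylated with acryloyl chloride at −78 °C to the vinyl ketone F4. Reagent-controlled reduction with catecholborane and the (S)-CBS oxazaborolidine, with vinyl as the small group, gives the (1R)-allylic alcohol F5. Acylation of F5 with 11 (Et3N, DMAP, CH2Cl2) gives 12.

Step 7 depends on the stability of chloroethynyllithium and of the α-hydroxy chloroynone, and over-addition is possible. The fallback sets out from 13 and comes back at 16. HC≡CMgBr (THF, −78 °C) opens the dioxolanone to the terminal ynone F6. Its alkyne C–H is then chlorinated with N-chlorosuccinimide and catalytic Ag2CO3 in acetone to give 16.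

**Further compounds**

F1 | step 8 | (1R,2R)-4-cyano-2-hydroxy-2-methyl-1-(oxiran-2-yl)-3-oxobutyl 2,4-bis(methoxymethoxy)-6-methylbenzoate | C[C@@](O)([C@H](OC(=O)c1c(C)cc(OCOC)cc1OCOC)C1CO1)C(=O)CC#N
F2 | step 8 | (1R,2R,6R)-2-hydroxy-6-(hydroxymethyl)-2-methyl-3,5-dioxocyclohexyl 2,4-bis(methoxymethoxy)-6-methylbenzoate | O=C1CC(=O)[C@](C)(O)[C@H](OC(=O)c2c(C)cc(OCOC)cc2OCOC)[C@H]1CO
F3 | step 8 | (1R,2R,6R)-2-hydroxy-6-(hydroxymethyl)-2-methyl-3-oxo-5-(tosyloxy)cyclohex-4-en-1-yl 2,4-bis(methoxymethoxy)-6-methylbenzoate | Cc1ccc(cc1)S(=O)(=O)OC1=CC(=O)[C@](C)(O)[C@H](OC(=O)c2c(C)cc(OCOC)cc2OCOC)[C@H]1CO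
F4 | step 5 | (2S,5R)-5-acryloyl-2-tert-butyl-5-methyl-1,3-dioxolan-4-one | C[C@]1(C(=O)C=C)O[C@H](C(C)(C)C)OC1=O
F5 | step 5 | (2S,5R)-2-tert-butyl-5-[(1R)-1-hydroxyprop-2-enyl]-5-methyl-1,3-dioxolan-4-one | C[C@]1([C@H](O)C=C)O[C@H](C(C)(C)C)OC1=O
F6 | step 7 | (1R,2R)-2-hydroxy-2-methyl-1-(oxiran-2-yl)-3-oxopent-4-yn-1-yl 2,4-bis(methoxymethoxy)-6-methylbenzoate | C[C@@](O)([C@H](OC(=O)c1c(C)cc(OCOC)cc1OCOC)C1CO1)C(=O)C#C
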